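**Plan**
1. Retrosynthesis: remove five O-benzyl ethers and a C8 bromine on ring D; cut the interflavan bond C4(upper)–C6(lower) to a 4-flavanyl cation, masked as the C3=C4 double bond of a (2S)-flav-3-ene, plus O-benzylated 8-bromo-epiafzelechin; cut O1–C2 of the upper pyran (ring C) to an open 1,3-diarylallyl alcohol; cut C2=C3 of its chalcone precursor (aldol).
2. Forward: the lower unit (rings D, E, F) is bought as (−)-epiafzelechin, O-benzylated and brominated at C8. The upper chain is joined by Claisen–Schmidt condensation and reduced, ring C is closed by O1–C2 bond formation, then C4–C6 coupling and one hydrogenolysis finish the route.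
3. Enabling feature: ring A of the upper unit carries O1 ortho and O7 para to C4a, so C4 ionises to an ortho-quinone methide in which O1=C8a–C4a=C4–C3=C2 is a 1-oxatriene. Its oxa-6π closure makes the O1–C2 bond and leaves C3=C4 as a latent C4 cation.
4. Stereochemistry: C2 and C3 of the lower unit are bought; C2 of the upper unit (S) is set by a chiral Brønsted acid in the ring closure; C4 of the upper unit (R) is relayed from C2 by trans (pseudo-axial) arylation of the ring-C cation; the C6 (not C8) linkage is enforced by the bromine.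
5. Helpers put in and taken out again: the O-benzyl groups, the C8 bromine and the C3=C4 unsaturation.

Key step: step 5

Remark: (−)-epiafzelechin is a catalogue natural product and is used as bought; atom numbers are flavan numbers (upper unit: rings A, B, C; lower unit: rings D, E, F).

Step 1
Reactants: 1 (−)-epiafzelechin
Product: 2 (2R,3R)-5,7-bis(benzyloxy)-2-[4-(benzyloxy)phenyl]chroman-3-ol (5,7,4′-tri-O-benzyl-epiafzelechin)
Conditions: BnBr (3.3 equiv), K2CO3, DMF, 0 °C → rt, Ar
Reagents that add atoms: benzyl bromide, BrCc1ccccc1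
Why: Williamson etherification in which K2CO3 deprotonates only the three phenols and not the C3 alcohol, and at or below room temperature the bought C2/C3 stereocentres should stay untouched.

Step 2
Reactants: 2 (2R,3R)-5,7-bis(benzyloxy)-2-[4-(benzyloxy)phenyl]chroman-3-ol
Product: 3 (2R,3R)-8-bromo-5,7-bis(benzyloxy)-2-[4-(benzyloxy)phenyl]chroman-3-ol
Conditions: NBS (1.05 equiv), CH2Cl2, −78 °C → rt
Reagents that add atoms: N-bromosuccinimide, O=C1CCC(=O)N1Br
Why: Electrophilic aromatic bromination of the phloroglucinol-type ring D should occur at C8 (between O1 and 7-OBn), the established site for O-benzylated flavan-3-ols, which installs the blocking group that later forces C–C bond formation to C6.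

Step 3
Reactants: 4 1-[4-(benzyloxy)-2-hydroxyphenyl]ethan-1-one; 5 4-(benzyloxy)benzaldehyde
Product: 6 (E)-1-[4-(benzyloxy)-2-hydroxyphenyl]-3-[4-(benzyloxy)phenyl]prop-2-en-1-one
Conditions: KOH (3 equiv), EtOH/H2O, rt; then 1 M HCl to pH 5
Reagents that add atoms: none
Why: Claisen–Schmidt (crossed aldol) condensation of the acetophenone enolate with the non-enolisable aldehyde, followed by E1cB loss of water to the (E)-enone.

Step 4
Reactants: 6 (E)-1-[4-(benzyloxy)-2-hydroxyphenyl]-3-[4-(benzyloxy)phenyl]prop-2-en-1-one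
Product: 7 rac-(E)-5-(benzyloxy)-2-{1-hydroxy-3-[4-(benzyloxy)phenyl]prop-2-en-1-yl}phenol
Conditions: NaBH4, CeCl3·7H2O, MeOH/THF, −20 °C; aq. NaHCO3 quench; crude product used at once, no silica
Reagents that add atoms: none
Why: Luche reduction should give 1,2-hydride addition to the enone, and the carbinol centre is made as a racemate on purpose because it is erased in step 5.

Step 5
Reactants: 7 rac-(E)-5-(benzyloxy)-2-{1-hydroxy-3-[4-(benzyloxy)phenyl]prop-2-en-1-yl}phenol
Product: 9 (2S)-7-(benzyloxy)-2-[4-(benzyloxy)phenyl]-2H-chromene, via vinylogous ortho-quinone methide 8 (not isolated)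
Conditions: (R)- or (S)-3,3′-bis(2,4,6-triisopropylphenyl)-BINOL N-triflylphosphoramide (5 mol%, the antipode that gives 2S), toluene (0.02 M), 4 Å MS, −78 → −40 °C; Et3N quench
Reagents that add atoms: none
Why: The acid ionises the doubly activated carbinol (ortho-OH and para-OBn on ring A) with loss of water to the vinylogous ortho-quinone methide 8, held as a hydrogen-bonded contact ion pair with the chiral phosphoramide anion, and the 1-oxatriene O1=C8a–C4a=C4–C3=C2 closes the pyran ring by thermal disrotatory oxa-6π electrocyclisation (formally a 6-endo-trig attack of the phenolic O1 on the allyl-cation terminus C2). The closest known reaction type is the chiral Brønsted acid-catalysed asymmetric intramolecular allylic substitution of ortho-hydroxyaryl allylic alcohols to 2H-chromenes through chiral contact ion pairs. The only new stereocentre, C2, is controlled by the catalyst anion bound at the O1–H of the protonated quinone methide, next to the bond being made, so the racemic carbinol centre of 7 is erased and the step is enantioconvergent. The step needs O1–C2 closure to outrun intermolecular capture of the cation and any uncatalysed racemic closure, which the intramolecular phenol, high dilution, molecular sieves and low temperature should secure, and it needs bonding at C2 and not at C4, which the six-membered ring size dictates. The new C3=C4 double bond, conjugated to ring A, is the handle from which the C4 cation is regenerated inside ring C in step 6, so this one event builds ring C in the (2S) form and prepares the stereocontrolled interflavan bond.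

Step 6
Reactants: 3 (2R,3R)-8-bromo-5,7-bis(benzyloxy)-2-[4-(benzyloxy)phenyl]chroman-3-ol; 9 (2S)-7-(benzyloxy)-2-[4-(benzyloxy)phenyl]-2H-chromene
Product: 10 (2R,3R)-8-bromo-5,7-bis(benzyloxy)-2-[4-(benzyloxy)phenyl]-6-{(2S,4R)-7-(benzyloxy)-2-[4-(benzyloxy)phenyl]chroman-4-yl}chroman-3-ol
Conditions: 3 (1 equiv), 9 (2 equiv, slow addition), TfOH (10 mol%), CH2Cl2, 4 Å MS, −40 °C; Et3N quench
Reagents that add atoms: none
Why: Markovnikov protonation at C3 regenerates the 4-flavanyl cation (stabilised by O1 and the para 7-OBn), which alkylates the only free nucleophilic ring carbon of 3 (C6, since C8 carries Br) in a Friedel–Crafts hydroarylation, the arene entering pseudo-axially on the face anti to the pseudo-equatorial 2-aryl group so that the 2,4-trans (4R) isomer should predominate, with any material from residual (2R)-chromene ending up in a separable diastereomer.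

Step 7
Reactants: 10 (2R,3R)-8-bromo-5,7-bis(benzyloxy)-2-[4-(benzyloxy)phenyl]-6-{(2S,4R)-7-(benzyloxy)-2-[4-(benzyloxy)phenyl]chroman-4-yl}chroman-3-ol
Product: 11 (2R,3R)-2-(4-hydroxyphenyl)-6-[(2S,4R)-7-hydroxy-2-(4-hydroxyphenyl)chroman-4-yl]chroman-3,5,7-triol (CNP0167324.2)
Conditions: H2 (1 atm), Pd(OH)2/C, NaOAc (1.2 equiv), THF/MeOH, rt
Reagents that add atoms: none
Why: Catalytic hydrogenolysis should cleave the five O-benzyl ethers and the aryl C–Br bond in one operation, the acetate buffer taking up HBr so that the interflavan bond, the two O1–C2 bonds and all four stereocentres are left as they are.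

**Compound list**
1 | (−)-epiafzelechin, (2R,3R)-2-(4-hydroxyphenyl)chroman-3,5,7-triol | O[C@@H]1Cc2c(O)cc(O)cc2O[C@@H]1c1ccc(O)cc1 | starting material
2 | (2R,3R)-5,7-bis(benzyloxy)-2-[4-(benzyloxy)phenyl]chroman-3-ol | O[C@@H]1Cc2c(OCc3ccccc3)cc(OCc3ccccc3)cc2O[C@@H]1c1ccc(OCc2ccccc2)cc1 | intermediate
3 | (2R,3R)-8-bromo-5,7-bis(benzyloxy)-2-[4-(benzyloxy)phenyl]chroman-3-ol | O[C@@H]1Cc2c(OCc3ccccc3)cc(OCc3ccccc3)c(Br)c2O[C@@H]1c1ccc(OCc2ccccc2)cc1 | intermediate
4 | 1-[4-(benzyloxy)-2-hydroxyphenyl]ethan-1-one | CC(=O)c1ccc(OCc2ccccc2)cc1O | starting material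
5 | 4-(benzyloxy)benzaldehyde | O=Cc1ccc(OCc2ccccc2)cc1 | starting material
6 | (E)-1-[4-(benzyloxy)-2-hydroxyphenyl]-3-[4-(benzyloxy)phenyl]prop-2-en-1-one | O=C(/C=C/c1ccc(OCc2ccccc2)cc1)c1ccc(OCc2ccccc2)cc1O | intermediate
7 | rac-(E)-5-(benzyloxy)-2-{1-hydroxy-3-[4-(benzyloxy)phenyl]prop-2-en-1-yl}phenol | OC(/C=C/c1ccc(OCc2ccccc2)cc1)c1ccc(OCc2ccccc2)cc1O | intermediate
8 | (6Z)-3-(benzyloxy)-6-{(2E)-3-[4-(benzyloxy)phenyl]prop-2-en-1-ylidene}cyclohexa-2,4-dien-1-one (vinylogous ortho-quinone methide, not isolated) | O=C1/C(=C\C=C\c2ccc(OCc3ccccc3)cc2)C=CC(OCc2ccccc2)=C1 | intermediate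
9 | (2S)-7-(benzyloxy)-2-[4-(benzyloxy)phenyl]-2H-chromene | C(c1ccccc1)Oc1ccc([C@@H]2C=Cc3ccc(OCc4ccccc4)cc3O2)cc1 | intermediate
10 | (2R,3R)-8-bromo-5,7-bis(benzyloxy)-2-[4-(benzyloxy)phenyl]-6-{(2S,4R)-7-(benzyloxy)-2-[4-(benzyloxy)phenyl]chroman-4-yl}chroman-3-ol | C(c1ccccc1)Oc1ccc([C@@H]2C[C@@H](c3c(OCc4ccccc4)c(Br)c4c(c3OCc3ccccc3)C[C@@H](O)[C@@H](c3ccc(OCc5ccccc5)cc3)O4)c3ccc(OCc4ccccc4)cc3O2)cc1 | intermediate
11 | (2R,3R)-2-(4-hydroxyphenyl)-6-[(2S,4R)-7-hydroxy-2-(4-hydroxyphenyl)chroman-4-yl]chroman-3,5,7-triol | Oc1ccc([C@@H]2C[C@@H](c3c(O)cc4c(c3O)C[C@@H](O)[C@@H](c3ccc(O)cc3)O4)c3ccc(O)cc3O2)cc1 | target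

**Totals**
Total steps: 7. Longest linear sequence: 5 steps (steps 3 to 7, from 4 and 5).

**Steps most likely to fail**

Step 5. The risk is insufficient enantiofacial control in the ring closure, or racemic closure of the very labile alcohol 7 during its isolation before the catalyst is present. The fallback gives up catalyst control and sets out from 7. A trace of AcOH in toluene at rt closes it to racemic 7-(benzyloxy)-2-[4-(benzyloxy)phenyl]-2H-chromene F1. F1 is coupled with enantiopure 3 under the conditions of step 6, and the desired product is separated by chromatography from its upper-unit diastereomer, the (2R,4S)-configured coupling product F2. The bought stereocentres of the lower unit act as the resolving handle, and the route is rejoined at 10.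

Step 6. The risks are self-condensation of the chromene (C3 of one molecule attacking the C4 cation of another), hydride-transfer disproportionation, slow attack by the bromine-deactivated ring D, and erosion of the C2 configuration by reversible O1–C2 heterolysis under protic acid. The fallback sets out from 9. Mukaiyama hydration (Co(acac)2, PhSiH3, O2, THF, then NaBH4) gives (2S)-7-(benzyloxy)-2-[4-(benzyloxy)phenyl]chroman-4-ol F3 as a mixture of C4 epimers, an electrophile precursor that is not itself a nucleophile. F3 is ionised with TMSOTf in CH2Cl2 at −78 °C in the presence of excess 3 (the established flavan-4-ol/arene Friedel–Crafts coupling, trans-selective for the same reason), and the route is rejoined at 10.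

Step 7. The risks are cleavage of the acid-sensitive interflavan bond by HBr released on the catalyst, over-reduction of the benzylic O1–C2 bonds, and incomplete loss of bromine through catalyst poisoning. The fallback sets out from 10 and separates the two tasks without hydrogen or palladium. Bromine–lithium exchange (n-BuLi, 2.2 equiv, THF, −78 °C, then MeOH) gives (2R,3R)-5,7-bis(benzyloxy)-2-[4-(benzyloxy)phenyl]-6-{(2S,4R)-7-(benzyloxy)-2-[4-(benzyloxy)phenyl]chroman-4-yl}chroman-3-ol F4. The benzyl ethers are then removed with BCl3 and pentamethylbenzene in CH2Cl2 at −78 °C, and the route is rejoined at 11.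

**Further compounds**
F1 | step 5 | racemic 7-(benzyloxy)-2-[4-(benzyloxy)phenyl]-2H-chromene | C(c1ccccc1)Oc1ccc(C2C=Cc3ccc(OCc4ccccc4)cc3O2)cc1
F2 | step 5 | (2R,3R)-8-bromo-5,7-bis(benzyloxy)-2-[4-(benzyloxy)phenyl]-6-{(2R,4S)-7-(benzyloxy)-2-[4-(benzyloxy)phenyl]chroman-4-yl}chroman-3-ol | C(c1ccccc1)Oc1ccc([C@H]2C[C@H](c3c(OCc4ccccc4)c(Br)c4c(c3OCc3ccccc3)C[C@@H](O)[C@@H](c3ccc(OCc5ccccc5)cc3)O4)c3ccc(OCc4ccccc4)cc3O2)cc1
F3 | step 6 | (2S)-7-(benzyloxy)-2-[4-(benzyloxy)phenyl]chroman-4-ol (C4 epimers) | OC1C[C@@H](c2ccc(OCc3ccccc3)cc2)Oc2cc(OCc3ccccc3)ccc12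
F4 | step 7 | (2R,3R)-5,7-bis(benzyloxy)-2-[4-(benzyloxy)phenyl]-6-{(2S,4R)-7-(benzyloxy)-2-[4-(benzyloxy)phenyl]chroman-4-yl}chroman-3-ol | C(c1ccccc1)Oc1ccc([C@@H]2C[C@@H](c3c(OCc4ccccc4)cc4c(c3OCc3ccccc3)C[C@@H](O)[C@@H](c3ccc(OCc5ccccc5)cc3)O4)c3ccc(OCc4ccccc4)cc3O2)cc1
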